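**Plan**
1. Retrosynthetic cuts, in order: the C5–vinyl bond of the stilbene (Mizoroki–Heck on a C5 iodide made from C5–H by iridium borylation), then O1–C7a of the dihydrofuran (copper-catalysed aryl ether formation), then C2–C3 (auxiliary-controlled syn aldol), then the one-carbon homologation of 2-bromo-3-methoxybenzaldehyde.
2. Enabling feature: C7a is an sp2 carbon of ring A between C7 (OMe) and C3a, and the chain C7a–C3a–C3–C2–O1 is a 2-(2-haloaryl)ethanol. C2 is benzylic and para to the syringyl oxygen, so it ionises too readily to serve as the electrophile; the oxygen is therefore joined to C7a.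
3. Forward order: arylacetyl imide; aldol joining ring A and the syringyl ring through C3–C2; reduction and silylation; the only ring closure (dihydrofuran, O1–C7a); C5 borylation, iodination and Heck attachment of the resorcinol ring; deprotection.
4. Stereochemistry: C2 (R) and C3 (S) are both set in the boron aldol by (R)-4-benzyl-2-oxazolidinone. The etherification breaks no bond at either centre, so the syn aldol pair becomes the trans ring. The E alkene comes from the Heck step.

Key step: step 8

Remark: the locants O1, C2, C3, C3a, C4–C7 and C7a are those of the 2,3-dihydrobenzofuran core of the target and are used for its precursors as well; ring A is the benzo ring of that core; 3,5-diacetoxystyrene is taken as a purchasable reagent.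

**Route**

Step 1
Reactants: 1 2-bromo-3-methoxybenzaldehyde
Product: 4 (2-bromo-3-methoxyphenyl)acetonitrile, via tosyloxazoline 2 (not isolated), via tosylvinylformamide 3 (not isolated)
Conditions: TosMIC, t-BuOK, DME, −40 °C; then MeOH, reflux
Reagents that add atoms: TosMIC (p-toluenesulfonylmethyl isocyanide), Cc1ccc(cc1)S(=O)(=O)C[N+]#[C-]
Why: Van Leusen reductive cyanation: the TosMIC anion adds to the aldehyde and cyclises to oxazoline 2, excess alkoxide opens it to the N-(1-tosylvinyl)formamide 3, and methanolysis removes the formyl group and expels sulfinate, leaving the nitrile with one extra carbon while the aryl bromide is untouched by alkoxide at these temperatures.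

Step 2
Reactants: 4 (2-bromo-3-methoxyphenyl)acetonitrile
Product: 5 (2-bromo-3-methoxyphenyl)acetic acid
Conditions: KOH, EtOH/H2O, reflux; then aq HCl
Reagents that add atoms: potassium hydroxide, [K+].[OH-]; water, O
Why: Alkaline nitrile hydrolysis through the primary amide gives the carboxylate, freed on acidification; the aryl bromide is not activated for substitution and the methyl ether is inert.

Step 3
Reactants: 5 (2-bromo-3-methoxyphenyl)acetic acid; 6 (R)-4-benzyl-2-oxazolidinone
Product: 8 (R)-4-benzyl-3-[(2-bromo-3-methoxyphenyl)acetyl]oxazolidin-2-one, via mixed pivalic anhydride 7 (not isolated)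
Conditions: PivCl, Et3N, THF, −20 °C; then 6, LiCl, −20 °C → rt
Reagents that add atoms: none
Why: N-Acylation through a mixed anhydride: pivaloyl chloride activates the acid, and the oxazolidinone, made nucleophilic by LiCl and Et3N, attacks the unhindered arylacetyl carbonyl and not the tert-butyl-shielded one.

Step 4
Reactants: 9 syringaldehyde
Product: 10 3,5-dimethoxy-4-(methoxymethoxy)benzaldehyde
Conditions: MOMCl, i-Pr2NEt, CH2Cl2, 0 °C → rt
Reagents that add atoms: chloromethyl methyl ether (MOMCl), COCCl
Why: Williamson-type O-alkylation of the phenoxide with the reactive α-chloro ether gives the MOM acetal, which is stable to base, hydride, the boron enolate and the copper, iridium and palladium steps and leaves with mild acid at the end.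

Step 5
Reactants: 8 (R)-4-benzyl-3-[(2-bromo-3-methoxyphenyl)acetyl]oxazolidin-2-one; 10 3,5-dimethoxy-4-(methoxymethoxy)benzaldehyde
Product: 13 (R)-4-benzyl-3-[(2R,3R)-2-(2-bromo-3-methoxyphenyl)-3-hydroxy-3-[3,5-dimethoxy-4-(methoxymethoxy)phenyl]propanoyl]oxazolidin-2-one, via Z boron enolate 11 (not isolated), via boron aldolate 12 (not isolated)
Conditions: Bu2BOTf, i-Pr2NEt, CH2Cl2, −78 → 0 °C; 10, −78 → 0 °C; then pH 7 buffer, MeOH, H2O2, 0 °C
Reagents that add atoms: none
Why: Evans syn aldol: soft enolisation gives the Z boron enolate 11, which adds to the aldehyde through a closed chair transition state with the auxiliary carbonyl turned away from the enolate oxygen, so the aldehyde meets the face opposite the benzyl group and both the aryl-bearing carbon (later C3) and the carbinol (later C2) are set as the (2R,3R) syn pair by the (R)-auxiliary.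

Step 6
Reactants: 13 syn aldol imide
Product: 14 (1R,2S)-2-(2-bromo-3-methoxyphenyl)-1-[3,5-dimethoxy-4-(methoxymethoxy)phenyl]propane-1,3-diol
Conditions: LiBH4, MeOH (1 equiv), THF, 0 °C
Reagents that add atoms: none
Why: Reductive cleavage of the imide (hydride attack at the exocyclic acyl carbonyl, then reduction of the aldehyde formed) gives the 1,3-diol and returns the auxiliary; no bond at either stereocentre is broken, and the aryl-bearing carbon changes from R to S only because CH2OH ranks below the carbinol carbon.

Step 7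
Reactants: 14 (1R,2S)-diol
Product: 15 (1R,2S)-2-(2-bromo-3-methoxyphenyl)-1-[3,5-dimethoxy-4-(methoxymethoxy)phenyl]-3-[(triisopropylsilyl)oxy]propan-1-ol
Conditions: TIPSCl, imidazole, DMF, 0 °C → rt
Reagents that add atoms: chlorotriisopropylsilane (TIPSCl), CC(C)[Si](Cl)(C(C)C)C(C)C
Why: Silylation with the bulky chlorosilane discriminates the primary from the hindered secondary benzylic hydroxyl; the triisopropylsilyl ether is chosen because it has no aromatic C–H for the later borylation and resists base-induced 1,5 O-to-O migration far better than smaller silyl ethers.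

Step 8
Reactants: 15 (1R,2S)-bromoaryl alcohol
Product: 16 triisopropyl{[(2R,3S)-7-methoxy-2-[3,5-dimethoxy-4-(methoxymethoxy)phenyl]-2,3-dihydrobenzofuran-3-yl]methoxy}silane (trans)
Conditions: CuI (10 mol %), 3,4,7,8-tetramethyl-1,10-phenanthroline (20 mol %), Cs2CO3 (2 equiv), toluene, 110 °C
Reagents that add atoms: none
Why: Intramolecular Ullmann-type C–O coupling: Cs2CO3 converts the secondary alcohol into a phenanthroline-ligated alkoxide of monovalent copper, the tethered C7a–Br bond adds oxidatively to give a six-membered trivalent copper aryl alkoxide, and C(sp2)–O reductive elimination releases the ether and returns monovalent copper. The closest known reaction is the copper- or palladium-catalysed cyclisation of 2-(2-haloaryl)ethanols to 2,3-dihydrobenzofurans. The dihydrofuran ring (O1, C2, C3, C3a, C7a) closes in a 5-exo sense by ipso substitution at the aromatic carbon C7a. No stereocentre is created; since no bond to C2 or C3 is broken, the (1R,2S) syn arrangement is carried unchanged into the trans (2R,3S) ring, which an ionising closure at the syringyl carbinol could not guarantee. The step needs chemoselective arylation of the secondary oxygen; the primary oxygen would close a ring of the same size, so it is blocked as the migration-resistant triisopropylsilyl ether, and the bromide is the only carbon–halogen bond present. Intramolecular delivery and the neighbouring C7 methoxy group should offset the steric shielding of the doubly ortho-substituted bromide.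

Step 9
Reactants: 16 trans dihydrobenzofuran core
Product: 17 triisopropyl{[(2R,3S)-7-methoxy-2-[3,5-dimethoxy-4-(methoxymethoxy)phenyl]-5-(4,4,5,5-tetramethyl-1,3,2-dioxaborolan-2-yl)-2,3-dihydrobenzofuran-3-yl]methoxy}silane
Conditions: [Ir(OMe)(cod)]2 (1.5 mol %), dtbpy (3 mol %), B2pin2 (1.0 equiv), THF, 80 °C
Reagents that add atoms: bis(pinacolato)diboron (B2pin2), CC1(C)OB(OC1(C)C)B1OC(C)(C)C(C)(C)O1
Why: Iridium-catalysed aromatic C–H borylation is governed by sterics: C5–H is the only aromatic C–H with no ortho substituent (C4–H is flanked by C3a and the C3 side chain, C6–H by the C7 methoxy group, and both syringyl C–H bonds are flanked on two sides), so the boryl group should enter at C5 alone.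

Step 10
Reactants: 17 C5 pinacol boronate
Product: 18 {[(2R,3S)-5-iodo-7-methoxy-2-[3,5-dimethoxy-4-(methoxymethoxy)phenyl]-2,3-dihydrobenzofuran-3-yl]methoxy}triisopropylsilane
Conditions: CuI (10 mol %), 1,10-phenanthroline (20 mol %), KI (1.5 equiv), MeOH/THF/H2O, air, 80 °C
Reagents that add atoms: potassium iodide, [K+].[I-]
Why: Copper-catalysed aerobic iododeboronation: the aryl group passes from boron to copper, air oxidises the aryl copper iodide to trivalent copper and C–I reductive elimination gives the iodide at the former C–B position; the medium stays neutral to mildly basic, which the MOM acetal and the silyl ether tolerate.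

Step 11
Reactants: 18 C5 iodide; 19 3,5-diacetoxystyrene
Product: 20 5-[(E)-2-[(2R,3S)-7-methoxy-2-[3,5-dimethoxy-4-(methoxymethoxy)phenyl]-3-{[(triisopropylsilyl)oxy]methyl}-2,3-dihydrobenzofuran-5-yl]ethenyl]-1,3-phenylene diacetate
Conditions: Pd(OAc)2 (5 mol %), P(o-tol)3 (10 mol %), Et3N, DMF, 90 °C
Reagents that add atoms: none
Why: Mizoroki–Heck reaction: the aryl iodide adds oxidatively to zerovalent palladium formed from Pd(OAc)2 and the phosphine, the aryl group is delivered to the unsubstituted alkene carbon of the styrene, and syn β-hydride elimination gives the E stilbene; Et3N in DMF should leave the aryl acetates in place.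

Step 12
Reactants: 20 protected stilbene diacetate
Product: 22 gnetucleistol F, via stilbene diol 21 (not isolated)
Conditions: K2CO3, MeOH/THF, 0 °C → rt; then 3 M aq HCl (excess), 40 °C
Reagents that add atoms: none
Why: Base-catalysed transesterification frees the two resorcinol hydroxyls, and after acidification the MOM acetal and the primary silyl ether are solvolysed by dilute methanolic HCl; no stereocentre is touched, and should C2–O1 open reversibly under acid it would reclose to the same, more stable trans ring under control of C3.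

**Compound list**

1 | 2-bromo-3-methoxybenzaldehyde | COc1cccc(C=O)c1Br | starting material
2 | 5-(2-bromo-3-methoxyphenyl)-4-tosyl-4,5-dihydro-1,3-oxazole (racemic, both centres lost later; not isolated) | COc1cccc(C2OC=NC2S(=O)(=O)c2ccc(C)cc2)c1Br | intermediate
3 | N-[2-(2-bromo-3-methoxyphenyl)-1-tosylethenyl]formamide (potassium salt in the flask; not isolated) | COc1cccc(C=C(NC=O)S(=O)(=O)c2ccc(C)cc2)c1Br | intermediate
4 | (2-bromo-3-methoxyphenyl)acetonitrile | COc1cccc(CC#N)c1Br | intermediate
5 | (2-bromo-3-methoxyphenyl)acetic acid | COc1cccc(CC(=O)O)c1Br | intermediate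
6 | (R)-4-benzyl-2-oxazolidinone | O=C1OC[C@@H](Cc2ccccc2)N1 | starting material
7 | (2-bromo-3-methoxyphenyl)acetic pivalic anhydride (not isolated) | COc1cccc(CC(=O)OC(=O)C(C)(C)C)c1Br | intermediate
8 | (R)-4-benzyl-3-[(2-bromo-3-methoxyphenyl)acetyl]oxazolidin-2-one | COc1cccc(CC(=O)N2[C@H](Cc3ccccc3)COC2=O)c1Br | intermediate
9 | syringaldehyde (4-hydroxy-3,5-dimethoxybenzaldehyde) | COc1cc(C=O)cc(OC)c1O | starting material
10 | 3,5-dimethoxy-4-(methoxymethoxy)benzaldehyde | COCOc1c(OC)cc(C=O)cc1OC | intermediate
11 | Z dibutylboron enolate of imide 8 (not isolated) | CCCCB(CCCC)O/C(=C\c1cccc(OC)c1Br)N1[C@H](Cc2ccccc2)COC1=O | intermediate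
12 | dibutylboron aldolate of 13 (not isolated) | COc1cccc([C@@H](C(=O)N2[C@H](Cc3ccccc3)COC2=O)[C@@H](OB(CCCC)CCCC)c2cc(OC)c(OCOC)c(OC)c2)c1Br | intermediate
13 | (R)-4-benzyl-3-[(2R,3R)-2-(2-bromo-3-methoxyphenyl)-3-hydroxy-3-[3,5-dimethoxy-4-(methoxymethoxy)phenyl]propanoyl]oxazolidin-2-one | COc1cccc([C@@H](C(=O)N2[C@H](Cc3ccccc3)COC2=O)[C@@H](O)c2cc(OC)c(OCOC)c(OC)c2)c1Br | intermediate
14 | (1R,2S)-2-(2-bromo-3-methoxyphenyl)-1-[3,5-dimethoxy-4-(methoxymethoxy)phenyl]propane-1,3-diol | COc1cccc([C@@H](CO)[C@@H](O)c2cc(OC)c(OCOC)c(OC)c2)c1Br | intermediate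
15 | (1R,2S)-2-(2-bromo-3-methoxyphenyl)-1-[3,5-dimethoxy-4-(methoxymethoxy)phenyl]-3-[(triisopropylsilyl)oxy]propan-1-ol | COc1cccc([C@@H](CO[Si](C(C)C)(C(C)C)C(C)C)[C@@H](O)c2cc(OC)c(OCOC)c(OC)c2)c1Br | intermediate
16 | triisopropyl{[(2R,3S)-7-methoxy-2-[3,5-dimethoxy-4-(methoxymethoxy)phenyl]-2,3-dihydrobenzofuran-3-yl]methoxy}silane | COc1cc([C@@H]2Oc3c(OC)cccc3[C@H]2CO[Si](C(C)C)(C(C)C)C(C)C)cc(OC)c1OCOC | intermediate
17 | C5 pinacol boronate of 16 | COc1cc([C@@H]2Oc3c(OC)cc(B4OC(C)(C)C(C)(C)O4)cc3[C@H]2CO[Si](C(C)C)(C(C)C)C(C)C)cc(OC)c1OCOC | intermediate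
18 | C5 iodide of 16 | COc1cc([C@@H]2Oc3c(OC)cc(I)cc3[C@H]2CO[Si](C(C)C)(C(C)C)C(C)C)cc(OC)c1OCOC | intermediate
19 | 3,5-diacetoxystyrene | C=Cc1cc(OC(C)=O)cc(OC(C)=O)c1 | starting material
20 | 5-[(E)-2-[(2R,3S)-7-methoxy-2-[3,5-dimethoxy-4-(methoxymethoxy)phenyl]-3-{[(triisopropylsilyl)oxy]methyl}-2,3-dihydrobenzofuran-5-yl]ethenyl]-1,3-phenylene diacetate | COc1cc([C@@H]2Oc3c(OC)cc(/C=C/c4cc(OC(C)=O)cc(OC(C)=O)c4)cc3[C@H]2CO[Si](C(C)C)(C(C)C)C(C)C)cc(OC)c1OCOC | intermediate
21 | 5-[(E)-2-[(2R,3S)-7-methoxy-2-[3,5-dimethoxy-4-(methoxymethoxy)phenyl]-3-{[(triisopropylsilyl)oxy]methyl}-2,3-dihydrobenzofuran-5-yl]ethenyl]benzene-1,3-diol (not isolated) | COc1cc([C@@H]2Oc3c(OC)cc(/C=C/c4cc(O)cc(O)c4)cc3[C@H]2CO[Si](C(C)C)(C(C)C)C(C)C)cc(OC)c1OCOC | intermediate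
22 | gnetucleistol F, 5-[(E)-2-[(2R,3S)-2-(4-hydroxy-3,5-dimethoxyphenyl)-3-(hydroxymethyl)-7-methoxy-2,3-dihydrobenzofuran-5-yl]ethenyl]benzene-1,3-diol | COc1cc([C@@H]2Oc3c(OC)cc(/C=C/c4cc(O)cc(O)c4)cc3[C@H]2CO)cc(OC)c1O | target

**Step count and risks**

Total: 12 steps. Longest linear sequence: 11 steps (1 → 4 → 5 → 8 → 13 → 14 → 15 → 16 → 17 → 18 → 20 → 22); step 4 is the side branch.

Step 8. What may go wrong: oxidative addition at the doubly ortho-substituted C7a–Br bond is slow, so the alkoxide is oxidised to the ketone or the bromide is reduced away before the ring closes. The fallback sets out from 15 and returns at 16. The bromide would be exchanged for lithium (n-BuLi, 2.2 equiv, THF, −78 °C, the first equivalent taken up by the hydroxyl), and the aryllithium trapped with B(OMe)3 and oxidised (NaOH, H2O2) to the phenol (1R,2S)-2-(2-hydroxy-3-methoxyphenyl)-1-[3,5-dimethoxy-4-(methoxymethoxy)phenyl]-3-[(triisopropylsilyl)oxy]propan-1-ol F1. Catalytic camphorsulfonic acid in CH2Cl2 at 0 °C should then ionise the syringyl carbinol, and the phenol oxygen would close O1–C2 on the face away from the C3 substituent, the trans ring also being the more stable one, to give 16. This fallback makes the ring at the other C–O bond and replaces stereoretention at C2 by control from C3.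

Step 5. What may go wrong: the hindered α-aryl boron enolate adds slowly to the electron-rich aldehyde, and on warming retro-aldol equilibration erodes conversion and diastereoselectivity. The fallback sets out from 5 and 10 and returns at 14; it replaces the reversible aldol by an irreversible acylation followed by a hydride reduction. Acid 5 would be attached, through anhydride 7 as in step 3, to (S)-4-benzyl-2-oxazolidinone to give (S)-4-benzyl-3-[(2-bromo-3-methoxyphenyl)acetyl]oxazolidin-2-one F2. Aldehyde 10 would be oxidised (NaClO2, NaH2PO4, 2-methyl-2-butene, t-BuOH/H2O; Pinnick oxidation) to 3,5-dimethoxy-4-(methoxymethoxy)benzoic acid F3 and converted under neutral conditions (1-chloro-N,N,2-trimethylpropenylamine, CH2Cl2) into 3,5-dimethoxy-4-(methoxymethoxy)benzoyl chloride F4. The chelated lithium enolate of F2 (LiN(i-Pr)2, THF, −78 °C) would be C-acylated by F4 on the face away from the benzyl group to give the (2R)-β-keto imide F5, which allylic strain should protect from enolisation. Because acylation of the chelated enolate and the boron aldol use opposite enolate faces, the (S)-auxiliary here gives the same (2R) centre as the (R)-auxiliary in step 5. Chelation-controlled reduction with Zn(BH4)2 (CH2Cl2/Et2O, −20 °C) should give the syn (2R,3R)-β-hydroxy imide F6, and LiBH4 as in step 6 would cleave it to diol 14.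

Step 10. What may go wrong: protodeboronation or Chan–Lam-type methoxylation and hydroxylation of the electron-rich arylboronate outrun iodide transfer. The fallback sets out from 17 and returns at 20, with no halide made. The pinacol ester would be cleaved (NaIO4, NH4OAc, acetone/H2O, rt) to the boronic acid [(2R,3S)-7-methoxy-2-[3,5-dimethoxy-4-(methoxymethoxy)phenyl]-3-{[(triisopropylsilyl)oxy]methyl}-2,3-dihydrobenzofuran-5-yl]boronic acid F7. This would be coupled directly with styrene 19 in a base-free oxidative Heck reaction (Pd(OAc)2, 2,9-dimethyl-1,10-phenanthroline, p-benzoquinone or air, MeCN, 40 °C): the aryl group passes from boron to divalent palladium, inserts the styrene and leaves by β-hydride elimination as the E stilbene 20, the acetates surviving the base-free medium.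

**Further compounds**

F1 | step 8 | (1R,2S)-2-(2-hydroxy-3-methoxyphenyl)-1-[3,5-dimethoxy-4-(methoxymethoxy)phenyl]-3-[(triisopropylsilyl)oxy]propan-1-ol | COc1cccc([C@@H](CO[Si](C(C)C)(C(C)C)C(C)C)[C@@H](O)c2cc(OC)c(OCOC)c(OC)c2)c1O
F2 | step 5 | (S)-4-benzyl-3-[(2-bromo-3-methoxyphenyl)acetyl]oxazolidin-2-one | COc1cccc(CC(=O)N2[C@@H](Cc3ccccc3)COC2=O)c1Br
F3 | step 5 | 3,5-dimethoxy-4-(methoxymethoxy)benzoic acid | COCOc1c(OC)cc(C(=O)O)cc1OC
F4 | step 5 | 3,5-dimethoxy-4-(methoxymethoxy)benzoyl chloride | COCOc1c(OC)cc(C(=O)Cl)cc1OC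
F5 | step 5 | (S)-4-benzyl-3-[(2R)-2-(2-bromo-3-methoxyphenyl)-3-[3,5-dimethoxy-4-(methoxymethoxy)phenyl]-3-oxopropanoyl]oxazolidin-2-one | COc1cccc([C@@H](C(=O)N2[C@@H](Cc3ccccc3)COC2=O)C(=O)c2cc(OC)c(OCOC)c(OC)c2)c1Br
F6 | step 5 | (S)-4-benzyl-3-[(2R,3R)-2-(2-bromo-3-methoxyphenyl)-3-hydroxy-3-[3,5-dimethoxy-4-(methoxymethoxy)phenyl]propanoyl]oxazolidin-2-one | COc1cccc([C@@H](C(=O)N2[C@@H](Cc3ccccc3)COC2=O)[C@@H](O)c2cc(OC)c(OCOC)c(OC)c2)c1Br
F7 | step 10 | [(2R,3S)-7-methoxy-2-[3,5-dimethoxy-4-(methoxymethoxy)phenyl]-3-{[(triisopropylsilyl)oxy]methyl}-2,3-dihydrobenzofuran-5-yl]boronic acid | COc1cc([C@@H]2Oc3c(OC)cc(B(O)O)cc3[C@H]2CO[Si](C(C)C)(C(C)C)C(C)C)cc(OC)c1OCOC
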